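**The decision.** The choice is how to dose into a catalyst that destroys itself in pairs.

the same everywhere: second substrate 0.680 M; free catalyst 0.54 mM; time 1.5 h
- gamma: starting material 0.34 M; reagent 0.408 M (fed, over 20 min); all else is in the flask from the start; the feed brings no volume worth counting
- delta: starting material 0.34 M (fed, over 20 min); reagent 0.408 M; all else is in the flask from the start; the feed brings no volume worth counting
- theta: starting material 0.34 M (in portions, 4, over 20 min); reagent 0.408 M; first portion at the start, last at 20 min
- eta: starting material 0.34 M; reagent 0.408 M; everything together at the start

- which flask leads in amount of target, in percent of the starting material charged ("all alike" within 1.5 percentage points) (gamma / delta / theta / eta / all alike)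
- how much target is there at the end, in percent of the starting material charged: gamma
- how much target is there at the end, in percent of the starting material charged: delta
- how much target is there at the end, in percent of the starting material charged: theta
- how much target is there at the end, in percent of the starting material charged: eta

- a species is counted by the starting material in it: one homo dimer counts as two
- where a step has two of a species, its rate is k times that concentration squared, and two are used at each turn
- run time (gamma): 1.5 h

    second substrate + reagent + free catalyst → free catalyst + second product (k1 = 350 /M²/min)
    2 free catalyst → spent catalyst (k2 = 530 /M/min)
    2 starting material → homo dimer (k3 = 0.17 /M/min)
    starting material + reagent + free catalyst → free catalyst + target (k4 = 7300 /M²/min)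

**Starting rate.** In eta, the step that turns starting material and reagent into target on free catalyst starts at 0.547 M/min. Free catalyst decays hyperbolically, with a lifetime of 1.75 min, the inverse of 2 times its death constant times its charge. By 1.5 h, this loss alone slows the rate by a factor of 52.5.

**The reach.** The target constant times the time integral of free catalyst is the catalyst reach, 27.3 /M. Integrating the rate of a pair with unequal charges against this reach, with side steps ignored, leaves 3.00% of the starting material. Starting material therefore slows the rate by a factor of 33.3 and reagent by 5.22, for a total of about 9135 with the catalyst factor.

**The crossing.** Starting material also pairs into homo dimer, but in eta the target step uses it 14 times as fast at the start. That gives a starting share of 93.3%. With side steps ignored, the same factors cut this lead to 1.69 by the end, so the share is an upper figure. This reckoning gives eta 90.5% target.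

**Forecast and result.** The forecast gives gamma 58%, delta 60%, theta 65% and eta 83%, with eta leading, since “any slow addition leaves material to arrive when little catalyst is left”. The simulation gives 48.7%, 59.9%, 62.1% and 85.8%, and eta leads.

**Gamma's loss.** Gamma has the same reach, but 63.7% of it passes while reagent is still being fed. Over the first 20 min, starting material averages 0.133 M in gamma against 0.0520 M in eta. Homo dimer ends at 49.8% in gamma and 10.9% in eta. Removing the dimer step shrinks the target gap between these flasks from 37 percentage points to 6.1 points.

**A neighbour.** A neighbour of eta has 0.24 M of reagent, which makes reagent the limiting reagent. The same reach leaves 2.02% of that reagent, which caps target at 69.2%. The neighbour's computed run leaves 2.64% of the reagent and gives 58.5% target, with 0.0348 M of second product.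

Its constants were set for the occasion; the rest is arithmetic.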